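**Retrosynthetic overview**
1. Target ⇐ double O-acetylation of 8,20-dihydroxyserrulat-14-en-19-oic acid.
2. C8–O (key step, new): aryl C–H → C–O by C20-hydroxyl-directed peri C–H silylation and Tamao oxidation; the methyl ester is hydrolysed in the same pot.
3. C20–O and the C1 centre: catalyst-controlled anti-Markovnikov hydroboration–oxidation of a 1-methylene tetralin.
4. Only one ring is built, the carbocyclic ring of the tetralin (the benzoate ring is bought; an oxasiline ring is transient in the key step): carbonylative B-alkyl Suzuki closure of an o-bromoaryl diene to the 1-tetralone, then Wittig methylenation.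
5. C4 (C11 from the chiral pool): copper/amine-catalysed α-arylation of (S)-citronellal with an aryl(mesityl)iodonium salt made from methyl 4-bromo-3-iodobenzoate.

**Notes**
- Positions are cited in serrulatane numbering: C1 bears C20 (CH2O), C4 bears the side chain (C11 onward), C6 bears the carboxyl carbon C19, C8 bears the aryl oxygen.
- Assumption: the catalyst antipodes named in steps 2 and 6 are those predicted by the usual facial models and are not confirmed; if the sense of induction proves opposite, the enantiomeric catalyst is used.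
- (S)-tBu-IPO is the iminopyridine–oxazoline ligand (S)-4-tert-butyl-2-[6-(1-{[2,6-di(propan-2-yl)phenyl]imino}ethyl)pyridin-2-yl]-4,5-dihydro-1,3-oxazole.

**Route**

Step 1
Reactants: 1 methyl 4-bromo-3-iodobenzoate
Product: 2 [2-bromo-5-(methoxycarbonyl)phenyl](2,4,6-trimethylphenyl)iodonium trifluoromethanesulfonate
Conditions: mCPBA, TfOH, mesitylene, CH2Cl2, 0 → 25 °C
Reagents that add atoms: mesitylene (Cc1cc(C)cc(C)c1); trifluoromethanesulfonic acid (OS(=O)(=O)C(F)(F)F)
Why: One-pot diaryliodonium synthesis (Olofsson type), in which mCPBA/TfOH oxidise the aryl iodide to a trivalent iodine species that substitutes mesitylene electrophilically; no stereocentre is involved.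

Step 2
Reactants: 2 [2-bromo-5-(methoxycarbonyl)phenyl](2,4,6-trimethylphenyl)iodonium trifluoromethanesulfonate; 3 (S)-citronellal [(3S)-3,7-dimethyloct-6-enal]
Product: 4 methyl 4-bromo-3-[(2S,3S)-3,7-dimethyl-1-oxooct-6-en-2-yl]benzoate
Conditions: CuBr (10 mol%), (2R,5R)-5-benzyl-2-tert-butyl-3-methylimidazolidin-4-one·Cl3CCO2H (20 mol%), NaHCO3, toluene/Et2O, 23 °C
Reagents that add atoms: none
Why: Enamine catalysis merged with copper catalysis (MacMillan α-arylation of aldehydes), in which the E-enamine of 3 is arylated by the aryl–copper species (trivalent copper) formed from 2 with mesityl as the non-transferred group, and the benzyl arm of the second-generation imidazolidinone blocks one enamine face so that C4 is set S by catalyst control next to the chiral-pool C11 centre.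

Step 3
Reactants: 4 methyl 4-bromo-3-[(2S,3S)-3,7-dimethyl-1-oxooct-6-en-2-yl]benzoate
Product: 5 methyl 4-bromo-3-[(3S,4S)-4,8-dimethylnona-1,7-dien-3-yl]benzoate
Conditions: Ph3PCH3Br, KN(SiMe3)2, THF, −78 → 0 °C
Reagents that add atoms: methyltriphenylphosphonium bromide (C[P+](c1ccccc1)(c1ccccc1)c1ccccc1.[Br-])
Why: Wittig methylenation with the non-stabilised ylide at low temperature, where carbonyl addition outruns enolisation so the α-aryl C4 centre is kept, and the aryl ester and bromide are inert.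

Step 4
Reactants: 5 methyl 4-bromo-3-[(3S,4S)-4,8-dimethylnona-1,7-dien-3-yl]benzoate
Product: 7 methyl (8S)-8-[(2S)-6-methylhept-5-en-2-yl]-5-oxo-5,6,7,8-tetrahydronaphthalene-2-carboxylate, via B-alkyl-9-BBN adduct 6 (not isolated)
Conditions: 9-BBN, THF, 0 → 25 °C; then Pd(OAc)2 (5 mol%), Xantphos (6 mol%), K3PO4, H2O, CO (1 atm), THF, 70 °C, 0.02 M
Reagents that add atoms: carbon monoxide ([C-]#[O+])
Why: 9-BBN hydroborates only the monosubstituted alkene, and oxidative addition of the electron-poor aryl bromide, CO insertion to the aroyl–palladium species and intramolecular B-alkyl transmetalation with reductive elimination close the six-membered ketone (carbonylative Suzuki–Miyaura cyclisation) without touching C4 or C11.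

Step 5
Reactants: 7 methyl (8S)-8-[(2S)-6-methylhept-5-en-2-yl]-5-oxo-5,6,7,8-tetrahydronaphthalene-2-carboxylate
Product: 8 methyl (8S)-5-methylidene-8-[(2S)-6-methylhept-5-en-2-yl]-5,6,7,8-tetrahydronaphthalene-2-carboxylate
Conditions: Ph3PCH3Br, KOt-Bu, THF, 0 → 25 °C
Reagents that add atoms: methyltriphenylphosphonium bromide (C[P+](c1ccccc1)(c1ccccc1)c1ccccc1.[Br-])
Why: Wittig methylenation of the aryl ketone, with C4 not α to the carbonyl and therefore not at risk, and the methyl ester much less electrophilic than the ketone.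

Step 6
Reactants: 8 methyl (8S)-5-methylidene-8-[(2S)-6-methylhept-5-en-2-yl]-5,6,7,8-tetrahydronaphthalene-2-carboxylate
Product: 10 methyl (5R,8S)-5-(hydroxymethyl)-8-[(2S)-6-methylhept-5-en-2-yl]-5,6,7,8-tetrahydronaphthalene-2-carboxylate, via pinacol boronate 9 (not isolated)
Conditions: (S)-tBu-IPO·CoCl2 (3 mol%), NaBHEt3 (6 mol%), HBpin, THF, 25 °C; then H2O2, aq NaOH, 0 °C
Reagents that add atoms: hydrogen peroxide (OO); pinacolborane (CC1(C)OBOC1(C)C, boron stays only in 9)
Why: Cobalt-hydride asymmetric anti-Markovnikov hydroboration of a 1,1-disubstituted aryl alkene followed by C–B oxidation with retention (the side-chain trisubstituted alkene and the ester do not react), in which hydride is delivered to C1 on the ligand-chosen face while cobalt sits on the exocyclic carbon, so catalyst control is relied on to override the remote C4 group (whose intrinsic bias favours the cis isomer) and give 1R, trans to the side chain, with any C1 epimer a separable diastereomer.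

Step 7
Reactants: 10 methyl (5R,8S)-5-(hydroxymethyl)-8-[(2S)-6-methylhept-5-en-2-yl]-5,6,7,8-tetrahydronaphthalene-2-carboxylate
Product: 14 (5R,8S)-4-hydroxy-5-(hydroxymethyl)-8-[(2S)-6-methylhept-5-en-2-yl]-5,6,7,8-tetrahydronaphthalene-2-carboxylic acid, via diethylsilyl ether 11 (not isolated), via peri-fused oxasiline 12 (not isolated), via diol methyl ester 13 (not isolated)
Conditions: Et2SiH2, [Ir(cod)OMe]2 (0.5 mol%), THF, 25 °C; then [Rh(cod)Cl]2 (2 mol%), Xantphos (4.4 mol%), norbornene, THF, 100 °C; then H2O2, KHCO3, THF/MeOH, 50 °C; then Na2S2O3; LiOH·H2O, H2O, 50 °C; HCl to pH 3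
Reagents that add atoms: hydrogen peroxide (OO); lithium hydroxide ([Li+].[OH-]); diethylsilane (CC[SiH2]CC, silicon stays only in 11 and 12)
Why: Proposed new method: peri C–H hydroxylation of a homobenzylic alcohol through a six-membered oxasiline, in which the O–SiEt2H group made from the C20 hydroxyl adds its Si–H bond to the rhodium–Xantphos centre, the wide-bite-angle complex cleaves the only aryl C–H bond within reach (C8–H, held beside C20–O by the tetralin frame and more reactive than the competing secondary C2–H) through a seven-membered rhodacycle, C–Si reductive elimination closes the ring with norbornene as hydrogen acceptor, Tamao oxidation then converts C8–Si into the C8–O bond at the same carbon and LiOH (added after the peroxide is quenched) frees the acid; the closest known reactions are the iridium-catalysed hydroxyl-directed ortho-silylation of benzylic alcohols (five-membered benzoxasiloles) and the rhodium–Xantphos δ-C(sp3)–H silylation of alcohols to 1,4-diols, neither of which, to my knowledge, has been shown for a δ (peri) aryl C–H bond; no stereocentre is touched.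

Step 8
Reactants: 14 (5R,8S)-4-hydroxy-5-(hydroxymethyl)-8-[(2S)-6-methylhept-5-en-2-yl]-5,6,7,8-tetrahydronaphthalene-2-carboxylic acid
Product: 15 (5R,8S)-4-(acetyloxy)-5-[(acetyloxy)methyl]-8-[(2S)-6-methylhept-5-en-2-yl]-5,6,7,8-tetrahydronaphthalene-2-carboxylic acid (8,20-diacetoxyserrulat-14-en-19-oic acid; the target)
Conditions: Ac2O, pyridine, DMAP (5 mol%), CH2Cl2, 0 → 25 °C; then H2O/THF; dilute HCl work-up
Reagents that add atoms: acetic anhydride (CC(=O)OC(C)=O)
Why: DMAP-catalysed O-acylation of the primary alcohol and the phenol, with the mixed anhydride formed at the carboxyl group hydrolysed back to the acid in the aqueous stage; no stereocentre is touched.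

**Compound list**
1 | methyl 4-bromo-3-iodobenzoate | COC(=O)c1ccc(Br)c(I)c1 | starting material
2 | [2-bromo-5-(methoxycarbonyl)phenyl](2,4,6-trimethylphenyl)iodonium trifluoromethanesulfonate | COC(=O)c1ccc(Br)c([I+]c2c(C)cc(C)cc2C)c1.[O-]S(=O)(=O)C(F)(F)F | intermediate
3 | (S)-citronellal, (3S)-3,7-dimethyloct-6-enal | C[C@@H](CCC=C(C)C)CC=O | starting material
4 | methyl 4-bromo-3-[(2S,3S)-3,7-dimethyl-1-oxooct-6-en-2-yl]benzoate | O=C[C@@H]([C@@H](C)CCC=C(C)C)c1cc(C(=O)OC)ccc1Br | intermediate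
5 | methyl 4-bromo-3-[(3S,4S)-4,8-dimethylnona-1,7-dien-3-yl]benzoate | C=C[C@@H]([C@@H](C)CCC=C(C)C)c1cc(C(=O)OC)ccc1Br | intermediate
6 | methyl 3-[(3S,4S)-1-(9-borabicyclo[3.3.1]nonan-9-yl)-4,8-dimethylnon-7-en-3-yl]-4-bromobenzoate | C1CCC2CCCC1B2CC[C@@H]([C@@H](C)CCC=C(C)C)c1cc(C(=O)OC)ccc1Br | intermediate (not isolated)
7 | methyl (8S)-8-[(2S)-6-methylhept-5-en-2-yl]-5-oxo-5,6,7,8-tetrahydronaphthalene-2-carboxylate | O=C1CC[C@@H]([C@@H](C)CCC=C(C)C)c2cc(C(=O)OC)ccc21 | intermediate
8 | methyl (8S)-5-methylidene-8-[(2S)-6-methylhept-5-en-2-yl]-5,6,7,8-tetrahydronaphthalene-2-carboxylate | C=C1CC[C@@H]([C@@H](C)CCC=C(C)C)c2cc(C(=O)OC)ccc21 | intermediate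
9 | methyl (5R,8S)-8-[(2S)-6-methylhept-5-en-2-yl]-5-[(4,4,5,5-tetramethyl-1,3,2-dioxaborolan-2-yl)methyl]-5,6,7,8-tetrahydronaphthalene-2-carboxylate | CC1(C)OB(C[C@@H]2CC[C@@H]([C@@H](C)CCC=C(C)C)c3cc(C(=O)OC)ccc32)OC1(C)C | intermediate (not isolated)
10 | methyl (5R,8S)-5-(hydroxymethyl)-8-[(2S)-6-methylhept-5-en-2-yl]-5,6,7,8-tetrahydronaphthalene-2-carboxylate | OC[C@@H]1CC[C@@H]([C@@H](C)CCC=C(C)C)c2cc(C(=O)OC)ccc21 | intermediate
11 | methyl (5R,8S)-5-{[(diethylsilyl)oxy]methyl}-8-[(2S)-6-methylhept-5-en-2-yl]-5,6,7,8-tetrahydronaphthalene-2-carboxylate | CC[SiH](CC)OC[C@@H]1CC[C@@H]([C@@H](C)CCC=C(C)C)c2cc(C(=O)OC)ccc21 | intermediate (not isolated)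
12 | peri-fused oxasiline: the methyl ester of 10 in which a diethylsilylene joins O-20 to C-8 (six-membered Si–O–C20–C1–C8a–C8 ring; 1R,4S,11S) | CC[Si]1(CC)OC[C@@H]2CC[C@@H]([C@@H](C)CCC=C(C)C)c3cc(C(=O)OC)cc1c32 | intermediate (not isolated)
13 | methyl (5R,8S)-4-hydroxy-5-(hydroxymethyl)-8-[(2S)-6-methylhept-5-en-2-yl]-5,6,7,8-tetrahydronaphthalene-2-carboxylate | OC[C@@H]1CC[C@@H]([C@@H](C)CCC=C(C)C)c2cc(C(=O)OC)cc(O)c21 | intermediate (not isolated)
14 | (5R,8S)-4-hydroxy-5-(hydroxymethyl)-8-[(2S)-6-methylhept-5-en-2-yl]-5,6,7,8-tetrahydronaphthalene-2-carboxylic acid | OC[C@@H]1CC[C@@H]([C@@H](C)CCC=C(C)C)c2cc(C(=O)O)cc(O)c21 | intermediate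
15 | (5R,8S)-4-(acetyloxy)-5-[(acetyloxy)methyl]-8-[(2S)-6-methylhept-5-en-2-yl]-5,6,7,8-tetrahydronaphthalene-2-carboxylic acid | CC(=O)OC[C@@H]1CC[C@@H]([C@@H](C)CCC=C(C)C)c2cc(C(=O)O)cc(OC(C)=O)c21 | target

**Totals**
Total step count: 8. Longest linear sequence: 8 steps (1 → 15; citronellal 3 enters at step 2).

**Three steps most likely to fail**

Step 7 (the proposed new method). The seven-membered rhodacycle may not form, silylation of the secondary C2–H may compete, and the trans isomer must place both ring substituents pseudo-equatorial to reach C8–H. The fallback uses known chemistry and installs the oxygen before C1 is built; it sets out from 7 and comes back at 13. Ketone 7 is hydrosilylated with Et2SiH2 and [Ir(cod)OMe]2 to the benzylic silyl ether methyl (8S)-5-[(diethylsilyl)oxy]-8-[(2S)-6-methylhept-5-en-2-yl]-5,6,7,8-tetrahydronaphthalene-2-carboxylate F6. Under [Ir(cod)OMe]2, 1,10-phenanthroline and norbornene (the published ketone/benzylic alcohol protocol, five-membered ring) this closes onto C8–H to the benzoxasilole of the tetralin (diethylsilylene joining O-1 and C-8) F7. H2O2/KHCO3 gives methyl (8S)-4,5-dihydroxy-8-[(2S)-6-methylhept-5-en-2-yl]-5,6,7,8-tetrahydronaphthalene-2-carboxylate F8, and MnO2 reoxidises the benzylic alcohol to methyl (8S)-4-hydroxy-8-[(2S)-6-methylhept-5-en-2-yl]-5-oxo-5,6,7,8-tetrahydronaphthalene-2-carboxylate F9. TBSCl/imidazole gives the silyl ether methyl (8S)-4-[(tert-butyldimethylsilyl)oxy]-8-[(2S)-6-methylhept-5-en-2-yl]-5-oxo-5,6,7,8-tetrahydronaphthalene-2-carboxylate F10, and Ph3PCH3Br/KOt-Bu gives methyl (8S)-4-[(tert-butyldimethylsilyl)oxy]-5-methylidene-8-[(2S)-6-methylhept-5-en-2-yl]-5,6,7,8-tetrahydronaphthalene-2-carboxylate F11. The conditions of step 6 give, through methyl (5R,8S)-4-[(tert-butyldimethylsilyl)oxy]-8-[(2S)-6-methylhept-5-en-2-yl]-5-[(4,4,5,5-tetramethyl-1,3,2-dioxaborolan-2-yl)methyl]-5,6,7,8-tetrahydronaphthalene-2-carboxylate F12, the alcohol methyl (5R,8S)-4-[(tert-butyldimethylsilyl)oxy]-5-(hydroxymethyl)-8-[(2S)-6-methylhept-5-en-2-yl]-5,6,7,8-tetrahydronaphthalene-2-carboxylate F13. Bu4NF then gives 13, which is saponified as in step 7 to 14.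

Step 4. Under CO the oxidative addition of the aryl bromide is slowed, and direct (non-carbonylative) B-alkyl coupling would give the indane. The fallback replaces the carbonylation by an intramolecular acylation of an aryl Grignard reagent; it sets out from 4 and comes back at 7. Aldehyde 4 and the stabilised ylide Ph3P=CHC(O)N(OMe)Me (CH2Cl2, 25 °C) give methyl 4-bromo-3-[(2E,4R,5S)-1-[methoxy(methyl)amino]-5,9-dimethyl-1-oxodeca-2,8-dien-4-yl]benzoate F4. Conjugate reduction with catalytic [(Ph3P)CuH]6 and polymethylhydrosiloxane gives methyl 4-bromo-3-[(4S,5S)-1-[methoxy(methyl)amino]-5,9-dimethyl-1-oxodec-8-en-4-yl]benzoate F5. Bromine–magnesium exchange with iPrMgCl·LiCl (THF, −15 °C) and attack of the aryl Grignard on the Weinreb amide closes ketone 7.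

Step 2. A β-branched aldehyde and an ortho-bromo aryl group are both outside the proven scope of the α-arylation. The fallback builds C4 and C11 together by iridium/amine dual catalysis; it sets out from 1 and comes back at 5. Iodine–magnesium exchange on 1 (iPrMgCl·LiCl, THF, −40 °C) and addition to acrolein give racemic methyl 4-bromo-3-(1-hydroxyprop-2-en-1-yl)benzoate F1. Stereodivergent α-allylation of 6-methylhept-5-enal (CC(C)=CCCCC=O) with F1 uses [Ir(cod)Cl]2, a chiral phosphoramidite–olefin ligand, a diarylprolinol silyl ether amine and (MeO)2P(O)OH, with the ligand/amine pairing chosen for the required isomer, and gives methyl 4-bromo-3-[(3S,4S)-4-formyl-8-methylnona-1,7-dien-3-yl]benzoate F2. TsNHNH2 converts it to the 4-methylbenzenesulfonylhydrazone of that aldehyde F3, and catecholborane followed by NaOAc·3H2O reduces CH=N–NHTs to CH3, which gives 5.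

**Further compounds**
F1 | step 2 | methyl 4-bromo-3-(1-hydroxyprop-2-en-1-yl)benzoate (racemic) | C=CC(O)c1cc(C(=O)OC)ccc1Br
F2 | step 2 | methyl 4-bromo-3-[(3S,4S)-4-formyl-8-methylnona-1,7-dien-3-yl]benzoate | C=C[C@@H]([C@@H](C=O)CCC=C(C)C)c1cc(C(=O)OC)ccc1Br
F3 | step 2 | 4-methylbenzenesulfonylhydrazone of methyl 4-bromo-3-[(3S,4S)-4-formyl-8-methylnona-1,7-dien-3-yl]benzoate | C=C[C@@H]([C@@H](/C=N/NS(=O)(=O)c1ccc(C)cc1)CCC=C(C)C)c1cc(C(=O)OC)ccc1Br
F4 | step 4 | methyl 4-bromo-3-[(2E,4R,5S)-1-[methoxy(methyl)amino]-5,9-dimethyl-1-oxodeca-2,8-dien-4-yl]benzoate | CON(C)C(=O)/C=C/[C@@H]([C@@H](C)CCC=C(C)C)c1cc(C(=O)OC)ccc1Br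
F5 | step 4 | methyl 4-bromo-3-[(4S,5S)-1-[methoxy(methyl)amino]-5,9-dimethyl-1-oxodec-8-en-4-yl]benzoate | CON(C)C(=O)CC[C@@H]([C@@H](C)CCC=C(C)C)c1cc(C(=O)OC)ccc1Br
F6 | step 7 | methyl (8S)-5-[(diethylsilyl)oxy]-8-[(2S)-6-methylhept-5-en-2-yl]-5,6,7,8-tetrahydronaphthalene-2-carboxylate (C5 epimers) | CC[SiH](CC)OC1CC[C@@H]([C@@H](C)CCC=C(C)C)c2cc(C(=O)OC)ccc21
F7 | step 7 | benzoxasilole of the tetralin (diethylsilylene joining O-1 and C-8; five-membered Si–O–C1–C8a–C8 ring; C1 epimers) | CC[Si]1(CC)OC2CC[C@@H]([C@@H](C)CCC=C(C)C)c3cc(C(=O)OC)cc1c32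
F8 | step 7 | methyl (8S)-4,5-dihydroxy-8-[(2S)-6-methylhept-5-en-2-yl]-5,6,7,8-tetrahydronaphthalene-2-carboxylate (C5 epimers) | OC1CC[C@@H]([C@@H](C)CCC=C(C)C)c2cc(C(=O)OC)cc(O)c21
F9 | step 7 | methyl (8S)-4-hydroxy-8-[(2S)-6-methylhept-5-en-2-yl]-5-oxo-5,6,7,8-tetrahydronaphthalene-2-carboxylate | O=C1CC[C@@H]([C@@H](C)CCC=C(C)C)c2cc(C(=O)OC)cc(O)c21
F10 | step 7 | methyl (8S)-4-[(tert-butyldimethylsilyl)oxy]-8-[(2S)-6-methylhept-5-en-2-yl]-5-oxo-5,6,7,8-tetrahydronaphthalene-2-carboxylate | O=C1CC[C@@H]([C@@H](C)CCC=C(C)C)c2cc(C(=O)OC)cc(O[Si](C)(C)C(C)(C)C)c21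
F11 | step 7 | methyl (8S)-4-[(tert-butyldimethylsilyl)oxy]-5-methylidene-8-[(2S)-6-methylhept-5-en-2-yl]-5,6,7,8-tetrahydronaphthalene-2-carboxylate | C=C1CC[C@@H]([C@@H](C)CCC=C(C)C)c2cc(C(=O)OC)cc(O[Si](C)(C)C(C)(C)C)c21
F12 | step 7 | methyl (5R,8S)-4-[(tert-butyldimethylsilyl)oxy]-8-[(2S)-6-methylhept-5-en-2-yl]-5-[(4,4,5,5-tetramethyl-1,3,2-dioxaborolan-2-yl)methyl]-5,6,7,8-tetrahydronaphthalene-2-carboxylate | CC1(C)OB(C[C@@H]2CC[C@@H]([C@@H](C)CCC=C(C)C)c3cc(C(=O)OC)cc(O[Si](C)(C)C(C)(C)C)c32)OC1(C)C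
F13 | step 7 | methyl (5R,8S)-4-[(tert-butyldimethylsilyl)oxy]-5-(hydroxymethyl)-8-[(2S)-6-methylhept-5-en-2-yl]-5,6,7,8-tetrahydronaphthalene-2-carboxylate | OC[C@@H]1CC[C@@H]([C@@H](C)CCC=C(C)C)c2cc(C(=O)OC)cc(O[Si](C)(C)C(C)(C)C)c21
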